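Two amounts are held against each other here: the J a flask makes, as a concentration, and the E it is charged with. Monday's flask and Wednesday's run have the same E and differ in Q.

all flasks: E 0.0714 M
- Monday's: Q 0.068 M (in portions, 4); the very flask that is asked about, followed so far; portions every 15 s
- Wednesday's: Q 0.046 M (in portions, 4); run made earlier; portions every 15 s
- flask: Q 0.068 M (in portions, 4); the portions of Q follow each other after 15 s, the first at the start; time 50 min

| run | time / min | Q / % | J / % | G / % |
|---|---|---|---|---|
| Monday's | 1.33 | 19.3 | 9.6 | 10.3 |
| Monday's | 4.00 | 18.2 | 17.8 | 10.3 |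
| Monday's | 8.00 | 17.2 | 21.8 | 9.3 |
| Monday's | 10.0 | 17.2 | 22.8 | 9.3 |
| Monday's | 15.0 | 16.6 | 23.5 | 9.5 |
| Wednesday's | 4.00 | 17.8 | 18.4 | 9.8 |
| Wednesday's | 12.0 | 16.1 | 24.8 | 8.8 |
| Wednesday's | 25.0 | 15.5 | 27.3 | 8.9 |
| Wednesday's | 40.0 | 15.6 | 27.4 | 8.4 |
| Wednesday's | 50.0 | 15.6 | 27.7 | 9.3 |

(each reading ± 0.3 percentage points)

* the state of affairs at 50 min: stopped, and by what, or still going (E has run out first / it is still moving / all of Q has reacted)
* part of the Q gone at 50 min
* the J standing at 50 min, as a percentage of the Q charged
* the G standing at 50 min, as a percentage of the Q charged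

- the numbers in the tables scatter with a standard deviation of 0.3 percentage points
- what has gone from Q into another species counts as reacted, even if it can come back
- the reaction counts as stopped when no species that holds the Q changes by six tenths of a point or more over the second half of the time

Wednesday's run stands flat from 25.0 min to 50.0 min with Q still at 15.6%, so Q is not what stopped it, and E is the likely end. Yet J as a concentration stands below the E charged in both runs, as the readings show:

Wednesday, at 50.0 min: 27.7% × 0.046 M / 0.0714 M = 17.8%

Monday, at 15.0 min: 23.5% × 0.068 M / 0.0714 M = 22.4%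

This ratio, J as a concentration over the E charged, is the E share, with one E supposed per J. Monday's Q is larger by a factor of 1.48, but its share at 15.0 min is larger by a factor of 1.26, so J as a percentage of Q stands lower in Monday's flask at that time than in Wednesday's run at 50.0 min. Monday's J gained 0.7 percentage points in its last 5.00 min, so the reckoning here puts its final J a little above 23.5%.

The forecast: E has run out first, with 83.7% of Q gone, J at 24.3% and G at 9.3%. Of its count of E it says: “This stoichiometry is a tentative inference”.

The flask gives: E has run out first, with 83.4% of Q gone, J at 24.4% and G at 9.14%.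

    Q ⇌ G (K = 0.550, k = 0.0754 s⁻¹)
    Q ⇌ L (K = 3.00, k = 0.214 s⁻¹)
    2 E → D (k = 0.187 L mol⁻¹ s⁻¹)
    Q + E → Z (k = 0.225 L mol⁻¹ s⁻¹)
    Z → J (k = 0.211 s⁻¹)

At 0.308 min in this flask, E goes to D 7.3 times as fast as it goes with Q to Z. At 50.0 min, with E, the limiting reagent, at 0%, D holds 0.0548 M of E and J holds 0.0166 M, a ratio of 3.30. The E share of this flask comes to 23.2% at 50.0 min. At 50.0 min the neighbour charged with 0.12 M of Q has an E share of 32.1%, above the 22.4% read in Monday's run at 15.0 min, while the neighbour's J stands at 19.1% of its Q.

The numbers in the tables are calculated from invented constants; noise was put on by code.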